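**Strategy.** Ring C is cut at both of its bonds to ring A (O1–C8a and C4–C4a): what remains, O1–C2–C3–C4, is an enantiopure 4-aryl-β-lactone, and ring A becomes a 3-alkoxyaryne. In the key step the aryne C4a–C8a unit inserts into the acyl C4–O1 bond of (S)-4-(4-acetoxyphenyl)oxetan-2-one, so the four-membered oxetanone is expanded by two atoms to the chromanone while the preformed C2 stereocentre is not touched and the 5-oxygen of the aryne fixes the regiochemistry. The precursors are a symmetric ortho-silylaryl triflate from 2-methylresorcinol and the β-lactone from an asymmetric transfer hydrogenation. The C6 methyl group then steers a para-Claisen–Cope shift of a 5-O-prenyl ether to C8.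

Key step: step 9

Remark: atom numbers follow the flavanone skeleton (O1, C2, C3, C4, C4a, C5–C8, C8a; ring A the phloroglucinol ring, ring B the 4-hydroxyphenyl group, ring C the pyranone); compounds 1, 9, 10 and 20 are taken as commercial.

Step 1
Reactants: 1 2-methylresorcinol
Product: 2 1,3-bis(methoxymethoxy)-2-methylbenzene
Conditions: MOMCl, i-Pr2NEt, CH2Cl2, 0 °C to rt
Reagents that add atoms: chloromethyl methyl ether, COCCl
Why: Williamson-type O-alkylation protects both phenols as MOM acetals, which should survive the organolithium, fluoride and aryne steps and come off with acid at the end.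

Step 2
Reactants: 2 1,3-bis(methoxymethoxy)-2-methylbenzene
Product: 4 3,5-bis(methoxymethoxy)-4-methylphenol, via aryl pinacol boronate 3 (not isolated)
Conditions: [Ir(OMe)(cod)]2 (1.5 mol%), 4,4'-di-tert-butyl-2,2'-bipyridine, B2pin2, THF, 80 °C; then 30% H2O2, aq. NaOH, 0 °C
Reagents that add atoms: bis(pinacolato)diboron, CC1(C)OB(OC1(C)C)B1OC(C)(C)C(C)(C)O1 (boron and pinacol of intermediate 3 only); hydrogen peroxide, OO
Why: The sterically governed [Ir(OMe)(cod)]2/bipyridine-catalysed C–H borylation (Hartwig–Miyaura type) should occur only at the one C–H not flanked by a substituent, and oxidation of the C–B bond then gives the symmetric phenol whose oxygen becomes O1.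

Step 3
Reactants: 4 3,5-bis(methoxymethoxy)-4-methylphenol
Product: 5 2-bromo-3,5-bis(methoxymethoxy)-4-methylphenol
Conditions: NBS (1.0 equiv), CH2Cl2, −78 to −20 °C
Reagents that add atoms: N-bromosuccinimide, BrN1C(=O)CCC1=O
Why: Electrophilic aromatic bromination ortho to the free OH; the two ortho positions are equivalent by symmetry, so only over-bromination has to be held back by stoichiometry and low temperature.

Step 4
Reactants: 5 2-bromo-3,5-bis(methoxymethoxy)-4-methylphenol
Product: 8 3,5-bis(methoxymethoxy)-4-methyl-2-(trimethylsilyl)phenyl trifluoromethanesulfonate, via aryl trimethylsilyl ether 6 (not isolated), via lithium 2-silylphenoxide 7 (not isolated)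
Conditions: (Me3Si)2NH, THF, 65 °C, evaporate; n-BuLi, THF, −100 to −78 °C; Tf2O, −78 °C
Reagents that add atoms: hexamethyldisilazane, C[Si](C)(C)N[Si](C)(C)C; trifluoromethanesulfonic anhydride, O=S(=O)(OS(=O)(=O)C(F)(F)F)C(F)(F)F; n-butyllithium, [Li]CCCC (lithium of intermediate 7 only)
Why: O-silylation, bromine–lithium exchange and 1,3 O-to-C silyl shift (retro-Brook rearrangement) put the silyl group on carbon and free the phenoxide for triflation, the standard entry to ortho-silylaryl triflate aryne precursors.

Step 5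
Reactants: 9 4-acetoxybenzoyl chloride, 10 3-tert-butoxy-3-oxopropanoic acid (mono-tert-butyl malonate)
Product: 12 tert-butyl 3-(4-acetoxyphenyl)-3-oxopropanoate, via acylmalonic half-ester 11 (not isolated)
Conditions: MgCl2, Et3N, MeCN, 0 °C to rt; then aq. citric acid
Reagents that add atoms: none
Why: MgCl2-mediated C-acylation of the malonate half-ester followed by decarboxylation on acidic work-up (Claisen-type β-keto ester synthesis) is mild enough to leave the aryl acetate intact.

Step 6
Reactants: 12 tert-butyl 3-(4-acetoxyphenyl)-3-oxopropanoate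
Product: 13 tert-butyl (3S)-3-(4-acetoxyphenyl)-3-hydroxypropanoate
Conditions: RuCl[(S,S)-TsDPEN](p-cymene) (1 mol%), HCO2H/Et3N (5:2), DMF, 25 °C
Reagents that add atoms: none
Why: Noyori–Ikariya asymmetric transfer hydrogenation, in which the aryl group of the ketone sits under the η6-arene of RuH[(S,S)-TsDPEN](p-cymene) (CH/π contact) so that hydride should be delivered to the face giving the (S)-benzylic alcohol, the only stereocentre of the target.

Step 7
Reactants: 13 tert-butyl (3S)-3-(4-acetoxyphenyl)-3-hydroxypropanoate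
Product: 14 (3S)-3-(4-acetoxyphenyl)-3-hydroxypropanoic acid
Conditions: CF3CO2H, CH2Cl2, 0 °C to rt
Reagents that add atoms: none
Why: Acidolysis of the tert-butyl ester (loss of isobutene) frees the acid without base, so the aryl acetate survives, and the electron-poor acetoxyphenyl group should keep the benzylic carbinol from ionising.

Step 8
Reactants: 14 (3S)-3-(4-acetoxyphenyl)-3-hydroxypropanoic acid
Product: 15 4-[(2S)-4-oxooxetan-2-yl]phenyl acetate
Conditions: PhSO2Cl, pyridine, 0 °C
Reagents that add atoms: none
Why: β-Lactonisation by carboxyl activation (mixed carboxylic–sulfonic anhydride attacked by the β-hydroxyl group) leaves the C–O bond at the stereocentre untouched, so the (S) configuration is retained.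

Step 9
Reactants: 8 3,5-bis(methoxymethoxy)-4-methyl-2-(trimethylsilyl)phenyl trifluoromethanesulfonate, 15 4-[(2S)-4-oxooxetan-2-yl]phenyl acetate
Product: 18 4-[(2S)-5,7-bis(methoxymethoxy)-6-methyl-4-oxochroman-2-yl]phenyl acetate, via aryne 16 (not isolated), via oxonium zwitterion 17 (not isolated)
Conditions: CsF (3 equiv), MeCN, 25 °C, slow addition of 8 (1.5 equiv)
Reagents that add atoms: none
Why: Proposed new method: fluoride-induced 1,2-elimination of 8 gives aryne 16, which is attacked by the ring oxygen of β-lactone 15 (ether-like because the four-membered ring weakens ester resonance) at C8a, the aryne carbon remote from the methoxymethoxy group, to give zwitterion 17 with the carbanion at C4a stabilised inductively by the neighbouring oxygen substituent. The C4a carbanion then adds to the adjacent oxonium-activated acyl carbon C4 and the acyl C4–O1 bond breaks (four-centre addition–elimination, as in an anionic Fries shift), so the aryne unit is inserted into the acyl C–O σ bond. Ring C is thus closed by ring expansion of the oxetanone by two atoms: O1–C8a forms first by nucleophilic addition to the aryne and C4–C4a second by intramolecular acyl transfer. The closest known reaction types are the aryne σ-insertion into the N–C(O) bond of β-lactams to give 2,3-dihydroquinolin-4-ones, the C–O insertion of arynes into carboxylic acids to give ortho-hydroxyaryl ketones and the aryne insertion into the C–O bond of epoxides. No stereocentre is created: none of the four bonds at C2 is made or broken, so the (S) configuration from step 6 should be carried over unchanged. The step needs regioselectivity (O1 to C8a, acyl to C4a), secured by the aryne distortion caused by the 3-alkoxy group, and chemoselectivity for ring-oxygen over carbonyl-oxygen attack and for acyl over benzylic attack of the carbanion, helped by the geometry of 17 and by the electron-poor 4-acetoxyphenyl group, which disfavours ionisation of the benzylic C2–O1 bond.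

Step 10
Reactants: 18 4-[(2S)-5,7-bis(methoxymethoxy)-6-methyl-4-oxochroman-2-yl]phenyl acetate
Product: 19 4-[(2S)-5-hydroxy-7-(methoxymethoxy)-6-methyl-4-oxochroman-2-yl]phenyl acetate
Conditions: BCl3 (1.05 equiv), CH2Cl2, −78 °C; then H2O
Reagents that add atoms: none
Why: Chelation-controlled Lewis-acid acetal cleavage: BCl3 bound between C4=O and the peri 5-oxygen should cleave the 5-O-MOM group preferentially and leave the 7-O-MOM ether and the acetate at −78 °C.

Step 11
Reactants: 19 4-[(2S)-5-hydroxy-7-(methoxymethoxy)-6-methyl-4-oxochroman-2-yl]phenyl acetate, 20 3-methylbut-2-en-1-ol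
Product: 21 4-[(2S)-7-(methoxymethoxy)-6-methyl-5-(3-methylbut-2-en-1-yloxy)-4-oxochroman-2-yl]phenyl acetate
Conditions: PPh3, DIAD, THF, 0 °C to rt
Reagents that add atoms: none
Why: Mitsunobu etherification of the hydrogen-bonded but acidic 5-OH with a primary allylic alcohol works under neutral conditions, which avoids the base-induced retro-oxa-Michael opening of ring C that would erode the C2 configuration.

Step 12
Reactants: 21 4-[(2S)-7-(methoxymethoxy)-6-methyl-5-(3-methylbut-2-en-1-yloxy)-4-oxochroman-2-yl]phenyl acetate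
Product: 24 4-[(2S)-5-hydroxy-7-(methoxymethoxy)-6-methyl-8-(3-methylbut-2-en-1-yl)-4-oxochroman-2-yl]phenyl acetate, via ortho-dienone 22 (not isolated), via para-dienone 23 (not isolated)
Conditions: Eu(fod)3 (10 mol%; fod = 6,6,7,7,8,8,8-heptafluoro-2,2-dimethyloctane-3,5-dionate), CHCl3, 60 °C
Reagents that add atoms: none
Why: Eu(fod)3 chelated between C4=O and O5 should accelerate the aromatic Claisen rearrangement, and because the ortho carbon C6 carries the methyl group the dienone 22 cannot enolise and undergoes a Cope shift to C8 (para-Claisen–Cope), the double allylic inversion delivering an un-inverted prenyl group before enolisation of 23 restores ring A.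

Step 13
Reactants: 24 4-[(2S)-5-hydroxy-7-(methoxymethoxy)-6-methyl-8-(3-methylbut-2-en-1-yl)-4-oxochroman-2-yl]phenyl acetate
Product: 25 6-methyl-8-prenylnaringenin, (2S)-5,7-dihydroxy-2-(4-hydroxyphenyl)-6-methyl-8-(3-methylbut-2-en-1-yl)-2,3-dihydro-4H-chromen-4-one
Conditions: HCl (1.25 M in MeOH), 25–40 °C
Reagents that add atoms: none
Why: Acid-catalysed transacetalisation of the MOM ether and methanolysis of the aryl acetate in one operation, under conditions that offer no enolate or chalcone pathway for epimerisation at C2 and are mild enough to limit addition of the 7-OH to the prenyl double bond.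

**Compound list**

1 | 2-methylresorcinol (2-methylbenzene-1,3-diol) | Cc1c(O)cccc1O | starting material
2 | 1,3-bis(methoxymethoxy)-2-methylbenzene | COCOc1cccc(OCOC)c1C | intermediate
3 | 2-[3,5-bis(methoxymethoxy)-4-methylphenyl]-4,4,5,5-tetramethyl-1,3,2-dioxaborolane | COCOc1cc(cc(OCOC)c1C)B1OC(C)(C)C(C)(C)O1 | intermediate (not isolated)
4 | 3,5-bis(methoxymethoxy)-4-methylphenol | COCOc1cc(O)cc(OCOC)c1C | intermediate
5 | 2-bromo-3,5-bis(methoxymethoxy)-4-methylphenol | COCOc1cc(O)c(Br)c(OCOC)c1C | intermediate
6 | [2-bromo-3,5-bis(methoxymethoxy)-4-methylphenoxy]trimethylsilane | COCOc1cc(O[Si](C)(C)C)c(Br)c(OCOC)c1C | intermediate (not isolated)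
7 | lithium 3,5-bis(methoxymethoxy)-4-methyl-2-(trimethylsilyl)phenoxide | COCOc1cc([O-])c(c(OCOC)c1C)[Si](C)(C)C.[Li+] | intermediate (not isolated)
8 | 3,5-bis(methoxymethoxy)-4-methyl-2-(trimethylsilyl)phenyl trifluoromethanesulfonate | COCOc1cc(OS(=O)(=O)C(F)(F)F)c(c(OCOC)c1C)[Si](C)(C)C | intermediate
9 | 4-acetoxybenzoyl chloride | CC(=O)Oc1ccc(cc1)C(Cl)=O | starting material
10 | 3-tert-butoxy-3-oxopropanoic acid (mono-tert-butyl malonate) | CC(C)(C)OC(=O)CC(O)=O | starting material
11 | 2-(4-acetoxybenzoyl)-3-tert-butoxy-3-oxopropanoic acid (present as its magnesium chelate) | CC(=O)Oc1ccc(cc1)C(=O)C(C(O)=O)C(=O)OC(C)(C)C | intermediate (not isolated)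
12 | tert-butyl 3-(4-acetoxyphenyl)-3-oxopropanoate | CC(=O)Oc1ccc(cc1)C(=O)CC(=O)OC(C)(C)C | intermediate
13 | tert-butyl (3S)-3-(4-acetoxyphenyl)-3-hydroxypropanoate | CC(=O)Oc1ccc(cc1)[C@@H](O)CC(=O)OC(C)(C)C | intermediate
14 | (3S)-3-(4-acetoxyphenyl)-3-hydroxypropanoic acid | CC(=O)Oc1ccc(cc1)[C@@H](O)CC(O)=O | intermediate
15 | 4-[(2S)-4-oxooxetan-2-yl]phenyl acetate, i.e. (S)-4-(4-acetoxyphenyl)oxetan-2-one | CC(=O)Oc1ccc(cc1)[C@@H]1CC(=O)O1 | intermediate
16 | 3,5-bis(methoxymethoxy)-4-methylbenzyne (1,2-didehydrobenzene) | COCOC1=C(C)C(OCOC)=CC#C1 | intermediate (not isolated)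
17 | O-arylated oxetanonium of 15 with the aryl carbanion at C4a (zwitterion, 2S) | CC(=O)Oc1ccc(cc1)[C@@H]1CC(=O)[O+]1C2=[C-]C(OCOC)=C(C)C(OCOC)=C2 | intermediate (not isolated)
18 | 4-[(2S)-5,7-bis(methoxymethoxy)-6-methyl-4-oxochroman-2-yl]phenyl acetate | CC(=O)Oc1ccc(cc1)[C@@H]1CC(=O)c2c(OCOC)c(C)c(OCOC)cc2O1 | intermediate
19 | 4-[(2S)-5-hydroxy-7-(methoxymethoxy)-6-methyl-4-oxochroman-2-yl]phenyl acetate | CC(=O)Oc1ccc(cc1)[C@@H]1CC(=O)c2c(O)c(C)c(OCOC)cc2O1 | intermediate
20 | 3-methylbut-2-en-1-ol (prenol) | CC(C)=CCO | starting material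
21 | 4-[(2S)-7-(methoxymethoxy)-6-methyl-5-(3-methylbut-2-en-1-yloxy)-4-oxochroman-2-yl]phenyl acetate | CC(=O)Oc1ccc(cc1)[C@@H]1CC(=O)c2c(OCC=C(C)C)c(C)c(OCOC)cc2O1 | intermediate
22 | 4-[(2S)-7-(methoxymethoxy)-6-methyl-6-(2-methylbut-3-en-2-yl)-4,5-dioxo-3,4,5,6-tetrahydro-2H-chromen-2-yl]phenyl acetate (both C6 epimers) | CC(=O)Oc1ccc(cc1)[C@@H]1CC(=O)C2=C(O1)C=C(OCOC)C(C)(C(C)(C)C=C)C2=O | intermediate (not isolated)
23 | 4-[(2S)-7-(methoxymethoxy)-6-methyl-8-(3-methylbut-2-en-1-yl)-4,5-dioxo-3,4,5,8-tetrahydro-2H-chromen-2-yl]phenyl acetate (both C8 epimers) | CC(=O)Oc1ccc(cc1)[C@@H]1CC(=O)C2=C(O1)C(CC=C(C)C)C(OCOC)=C(C)C2=O | intermediate (not isolated)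
24 | 4-[(2S)-5-hydroxy-7-(methoxymethoxy)-6-methyl-8-(3-methylbut-2-en-1-yl)-4-oxochroman-2-yl]phenyl acetate | CC(=O)Oc1ccc(cc1)[C@@H]1CC(=O)c2c(O)c(C)c(OCOC)c(CC=C(C)C)c2O1 | intermediate
25 | 6-methyl-8-prenylnaringenin, (2S)-5,7-dihydroxy-2-(4-hydroxyphenyl)-6-methyl-8-(3-methylbut-2-en-1-yl)-2,3-dihydro-4H-chromen-4-one | CC(C)=CCc1c(O)c(C)c(O)c2c1O[C@H](c1ccc(O)cc1)CC2=O | target

**Step count and risks**

Total step count: 13. Longest linear sequence: 9 steps (steps 1–4 or 5–8, then 9–13).

Steps most likely to fail:

1. Step 9. The weakly nucleophilic lactone oxygen may fail to intercept the aryne, which then reacts with itself. Attack through the carbonyl oxygen may open the lactone by way of a benzylic cation with loss of configuration. Fluoride may open ring C of the product by retro-oxa-Michael reaction (racemisation) or cleave the aryl acetate. The fallback uses known chemistry only, sets out from 13 and 8 and returns at 19. CsF in MeCN generates aryne 16, which is O-arylated by the secondary alcohol of 13 (addition of an alcohol O–H to an aryne; the carbinol C–O bond is not touched, so the centre stays S) to give tert-butyl (3S)-3-(4-acetoxyphenyl)-3-[3,5-bis(methoxymethoxy)-4-methylphenoxy]propanoate F1. CF3CO2H in wet CH2Cl2 should then remove the tert-butyl ester and both MOM groups to give (3S)-3-(4-acetoxyphenyl)-3-(3,5-dihydroxy-4-methylphenoxy)propanoic acid F2. Intramolecular Friedel–Crafts acylation of the phloroglucinol-type ring ((CF3CO)2O, CH2Cl2, 0 °C; the two ortho positions are equivalent) should close ring C to 4-[(2S)-5,7-dihydroxy-6-methyl-4-oxochroman-2-yl]phenyl acetate F3. MOMCl (1 equiv) with i-Pr2NEt should etherify only the non-chelated 7-OH and so give 19.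

2. Step 10. Chelation control may be lost, so that both acetals or the 7-O-acetal are cleaved. The fallback gives up the differentiation of the two ring-A oxygens, sets out from 18 and returns at 25. HCl in MeOH should remove both MOM groups and the acetate to give (2S)-5,7-dihydroxy-2-(4-hydroxyphenyl)-6-methyl-2,3-dihydro-4H-chromen-4-one F4. Friedel–Crafts C-prenylation with 2-methylbut-3-en-2-ol and BF3·OEt2 in dioxane at rt can attack ring A only at C8, because C6 carries the methyl group, and should give 25 directly.

3. Step 11 (and with it the rearrangement of step 12). Etherification of the hydrogen-bonded 5-OH, flanked by the C6 methyl group, may stall, or the basic betaine may open ring C and erode the configuration. The fallback replaces the sigmatropic route by a cross-coupling, sets out from 18 and returns at 25. N-Iodosuccinimide in MeCN should iodinate C8, the only free position of the electron-rich ring A, to give 4-[(2S)-8-iodo-5,7-bis(methoxymethoxy)-6-methyl-4-oxochroman-2-yl]phenyl acetate F5. Stille coupling with tributyl(3-methylbut-2-en-1-yl)stannane (Pd(PPh3)4, a zerovalent palladium complex, DMF, 90 °C) should give 4-[(2S)-5,7-bis(methoxymethoxy)-6-methyl-8-(3-methylbut-2-en-1-yl)-4-oxochroman-2-yl]phenyl acetate F6. HCl in MeOH as in step 13 then gives 25.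

Further compounds

F1 | step 9 | tert-butyl (3S)-3-(4-acetoxyphenyl)-3-[3,5-bis(methoxymethoxy)-4-methylphenoxy]propanoate | CC(=O)Oc1ccc(cc1)[C@@H](Oc1cc(OCOC)c(C)c(OCOC)c1)CC(=O)OC(C)(C)C
F2 | step 9 | (3S)-3-(4-acetoxyphenyl)-3-(3,5-dihydroxy-4-methylphenoxy)propanoic acid | CC(=O)Oc1ccc(cc1)[C@@H](Oc1cc(O)c(C)c(O)c1)CC(O)=O
F3 | step 9 | 4-[(2S)-5,7-dihydroxy-6-methyl-4-oxochroman-2-yl]phenyl acetate | CC(=O)Oc1ccc(cc1)[C@@H]1CC(=O)c2c(O)c(C)c(O)cc2O1
F4 | step 10 | (2S)-5,7-dihydroxy-2-(4-hydroxyphenyl)-6-methyl-2,3-dihydro-4H-chromen-4-one | Cc1c(O)cc2O[C@H](c3ccc(O)cc3)CC(=O)c2c1O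
F5 | step 11 | 4-[(2S)-8-iodo-5,7-bis(methoxymethoxy)-6-methyl-4-oxochroman-2-yl]phenyl acetate | CC(=O)Oc1ccc(cc1)[C@@H]1CC(=O)c2c(OCOC)c(C)c(OCOC)c(I)c2O1
F6 | step 11 | 4-[(2S)-5,7-bis(methoxymethoxy)-6-methyl-8-(3-methylbut-2-en-1-yl)-4-oxochroman-2-yl]phenyl acetate | CC(=O)Oc1ccc(cc1)[C@@H]1CC(=O)c2c(OCOC)c(C)c(OCOC)c(CC=C(C)C)c2O1
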